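## Structural features

The target is a flat, achiral 1H-indole in which the benzo ring A (C3a, C4, C5, C6, C7, C7a) is fused through the C3a–C7a bond to the pyrrole ring B (N1, C2, C3, C3a, C7a). It carries four bromine atoms, two on ring B (C2, C3) and two on neighbouring carbons of ring A (C5, C6), so that only N1–H, C4–H and C7–H remain; there is no stereocentre. The fragile part is the 2,3-dibromopyrrole half with its free N–H: the C2–Br bond of this enamine-like unit is sensitive to acid, water (oxindole formation), light and oxidants, so these two bromines should arrive last. Once aryl bromides are present, palladium chemistry, alkyllithium reagents and catalytic hydrogenation are excluded. The real difficulty is regiochemical and lies in ring A: C2 and C3 accept electrophilic bromine by the innate reactivity of indole, but the 5,6-pattern cannot be written cleanly onto a plain indole, and any ring-B closure onto a free C–H of a 3,4-dibrominated aniline would give 4,5- and 5,6-isomers. The key step uses the fact that C2 of ring B maps onto the formyl carbon of an ortho-aminobenzaldehyde and C3 onto one carbon inserted between that formyl carbon and C3a. Because the formyl-bearing aryl carbon becomes C3a and the nitrogen-bearing carbon becomes C7a, the C5 and C6 bromines are fixed on the benzaldehyde before ring B exists, and the ester that comes in on C3 later leaves as carbon dioxide when bromine enters C3 ipso.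

## Logic of the disconnections

**8 ⇒ 6 (through 7).** The two C–Br bonds of ring B are cut, C2–Br back to C2–H and C3–Br back to a C3–CO2H bond. These are the labile bromines and they sit on the carbons that an indole offers to electrophiles, so they belong at the very end. A carboxyl group on C3 is a traceless stand-in, because electrophilic bromine attacking a carboxyl-bearing C3 is followed by loss of carbon dioxide. The gain is that every earlier compound carries only the two robust aryl bromides. The forward step must deliver exactly two bromine atoms, first at C3 (ipso) and then at C2 (through 7), must leave C4 and C7 alone, and must keep water away from the C3-brominated indolenine.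

**6 ⇒ 5.** The O–ethyl bond of the ester is restored; no skeletal bond is cut. The ring construction delivers C3 as an ester, while the ipso substitution needs the free acid. Nothing is gained in simplicity, but 5 is the direct product of the ring-forming step. The forward hydrolysis must overcome the low electrophilicity of a vinylogous carbamate whose N–H is deprotonated first, and the acid must be liberated cold so that carbon dioxide is not lost before bromine arrives.

**5 ⇒ 2 + 3 (through 4).** Three bonds of ring B are cut together: N1–C2, C2–C3 and C3–C3a. C2 maps onto the formyl carbon of 2, C3 with its ester onto the diazo carbon of 3, and C3–C3a arises from a 1,2-shift of the aryl group onto the inserted carbon, with 4 as the open-chain stage after the shift. This removes the whole pyrrole ring and leaves a benzene with nitrogen and a formyl group on adjacent carbons, so the bromine positions are locked on 2 and no cyclisation onto an unsubstituted aryl position is needed. The demand is chemoselectivity in the diazonium intermediate: the aryl group, not the formyl hydrogen, must migrate although two bromines make the ring a poorer migrating group. The amine of 2 is deliberately left unprotected, since an acyl or sulfonyl group would withdraw the lone pair that assists migration and would add steps.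

**2 ⇒ 1.** The C5–Br bond of the benzaldehyde (the later indole C5–Br) is cut. The amino group directs an electrophile to its para position, which is this carbon, and the formyl group (meta) and the C4 bromine (ortho) point the same way. A nitration–reduction sequence on a pre-dibrominated benzaldehyde would cost one more step, need mixed acid and rest on a weaker regiochemical preference. The gain is a commercial monobromide and a one-step entry to the key precursor. The forward step must stop at monobromination and spare C3, the ortho position wedged between the amino group and the C4 bromine.

## Other disconnections considered

**Alternative 1:** The cut is C3a–C7a, C4–C5 and C6–C7, that is ring A together with ring B at the indoline level. In the forward sense the ynamide diyne N-(but-3-yn-1-yl)-N-ethynyl-4-methylbenzenesulfonamide A1 and bis(trimethylsilyl)acetylene A2 would be cotrimerised on CpCo(CO)2 in a (2+2+2) cycloaddition to give 1-tosyl-5,6-bis(trimethylsilyl)indoline A3. Ipso-bromodesilylation at C5 and C6, dehydrogenation of the indoline, removal of the sulfonyl group and bromination of C2 and C3 would follow.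
- In favour: two rings and three C–C bonds arise in one operation, which is more construction per step than the chosen key step (one ring, three bonds); on this point the alternative is the better plan. The 5,6-pattern is as secure as in the chosen plan, since bromine enters where silicon sits; here the two are equal. There is no migration competition.
- Against: A1 is a terminal ynamide that needs its own multistep preparation. The cotrimerisation needs a large excess of A2 and slow addition of A1 to hold back self-trimerisation. The second bromodesilylation is slowed by the first bromine, so protodesilylation can intrude. About four operations separate A3 from the target.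
- Comparison: it would run to roughly nine steps against four and uses a toxic, volatile metal carbonyl, whereas the chosen plan uses a diazo ester.

**Alternative 2:** The cut is C3a–C4 and C7–C7a, ring A alone. 3,4-Dibromothiophene 1,1-dioxide A4 would add as an electron-poor diene across the enecarbamate double bond of tert-butyl 2,3-dihydro-1H-pyrrole-1-carboxylate A5. Cheletropic loss of SO2 from the bridged sulfone would leave racemic tert-butyl cis-5,6-dibromo-2,3,3a,7a-tetrahydro-1H-indole-1-carboxylate A6, cis by suprafacial addition. Dehydrogenation of ring A and then of ring B, removal of the carbamate and C2/C3 bromination would complete the route.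
- In favour: the inverse-electron-demand pairing is well matched, the symmetric diene places the two bromines unambiguously (equal to the chosen plan), and no metal, Lewis acid or diazo compound is needed. The pericyclic course is more predictable than a migration competition; on mechanism the alternative is the better.
- Against: A4 has to be made by peroxide oxidation of the thiophene and tends to dimerise. The cyclohexadiene of A6 can add a second dienophile. Two stereocentres are set only to be erased, and two dehydrogenations are needed on a substrate with vinylic bromides.
- Comparison: at least six steps against four.

**Alternative 3:** The cut is N1–C7a and C3–C3a, ring B alone. Fluoride (CsF) would release the symmetric dibromoaryne from 4,5-dibromo-2-(trimethylsilyl)phenyl trifluoromethanesulfonate A7. The carbamate nitrogen of methyl 2-[(tert-butoxycarbonyl)amino]prop-2-enoate A8 would add to it, and the aryl anion would close onto the acrylate β-carbon (5-endo-trig) to give racemic methyl 1-(tert-butoxycarbonyl)-5,6-dibromoindoline-2-carboxylate A9.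
- In favour: the aryne is symmetric, so regiochemistry is as secure as in the chosen plan (equal), and the conditions are mild. The C2 carboxylate could serve as an ipso handle for bromine at C2, the less nucleophilic position; that would be an advantage over the chosen plan, which brominates C2 by direct substitution.
- Against: A7 is not a stock compound, and the usual silyl triflate synthesis by halogen–metal exchange would have to discriminate among three C–Br bonds. Protonation of the aryl anion competes with ring closure. Dehydrogenation, ester hydrolysis, carbamate removal and two brominations remain after A9.
- Comparison: about eight or nine steps against four, with one stereocentre made and destroyed.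

Key step: step 2

Assumption: 1 is taken to be a commercial, storable solid and 3 is used as its commercial solution in CH2Cl2; the amine of 2 is carried unprotected.

## Route

**Step 1**
Reactants: 1 2-amino-4-bromobenzaldehyde
Product: 2 2-amino-4,5-dibromobenzaldehyde
Conditions: NBS (1.0 equiv, portionwise), MeCN, 0 °C to rt, dark
Reagents that add atoms: N-bromosuccinimide, O=C1CCC(=O)N1Br
Why: Electrophilic aromatic bromination of an aniline; the amino group directs para to C5, where the meta-directing formyl group and the ortho-directing C4 bromine agree, while the ortho site C3 is crowded between NH2 and Br. One equivalent at low temperature on a ring that the new bromine deactivates further should stop the reaction at the monobromination stage.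

**Step 2**
Reactants: 2 2-amino-4,5-dibromobenzaldehyde; 3 ethyl diazoacetate
Product: 5 ethyl 5,6-dibromo-1H-indole-3-carboxylate, via ethyl 2-(2-amino-4,5-dibromophenyl)-3-oxopropanoate 4 (not isolated)
Conditions: BF3·OEt2 (1.2 equiv), CH2Cl2, 0 °C; 3 (1.5 equiv, CH2Cl2 solution) added slowly, then rt; aq NaHCO3
Reagents that add atoms: none
Why: BF3 binds the formyl oxygen of 2, the basic end of this vinylogous formamide; the nucleophilic diazo carbon of 3 adds to the activated formyl carbon (C2–C3), and the β-oxido diazonium ion loses N2 while the aryl group shifts to the diazonium carbon (C3–C3a), which unveils the formyl group of 4. The closest known reaction type is the Lewis-acid homologation of aldehydes with diazo esters (Roskamp reaction), diverted from hydride to aryl migration as in the known BF3-promoted conversion of 2-aminobenzaldehydes into indole-3-carboxylates; the dibrominated ring is a new substrate, not a new reaction. Ring B closes by 5-exo-trig attack of the ortho amino group on the new aldehyde of 4 (N1–C2), and loss of water from the hemiaminal gives the aromatic pyrrole ring. No stereocentre is set: the α-carbon of 4 is a transient, enolisable centre that ends as the sp2 carbon C3. The selectivity needed is aryl over hydride migration, since a hydride shift would lead to a β-keto ester and on to a quinolinone by lactamisation. It should be secured by the nitrogen lone pair, which stays conjugated with the ring because boron sits on oxygen, and which stabilises the bridged arenium-like transition state, and by a rotamer that places the aryl group anti-periplanar to the departing N2. Because the shift is ipso, the formyl-bearing carbon of 2 becomes C3a and the bromines end at C5 and C6 without any closure onto a free aryl C–H. Slow addition of dilute 3 keeps N2 evolution under control and limits a second insertion.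

**Step 3**
Reactants: 5 ethyl 5,6-dibromo-1H-indole-3-carboxylate
Product: 6 5,6-dibromo-1H-indole-3-carboxylic acid
Conditions: NaOH (2 M aq, 5 equiv), EtOH, reflux; then HCl (1 M), 0 °C, pH 3
Reagents that add atoms: sodium hydroxide, [Na+].[OH-]
Why: Ester saponification (BAc2); the N–H is deprotonated first, so excess base and heat are needed, which the unactivated aryl bromides tolerate. Cold acidification and drying without heat should avoid premature protodecarboxylation.

**Step 4**
Reactants: 6 5,6-dibromo-1H-indole-3-carboxylic acid
Product: 8 2,3,5,6-tetrabromo-1H-indole, via 3,5,6-tribromo-1H-indole 7 (not isolated)
Conditions: NBS (2.05 equiv, two portions), dry DMF (dilute), 0 °C to rt, dark, N2; aq Na2S2O3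
Reagents that add atoms: N-bromosuccinimide, O=C1CCC(=O)N1Br
Why: Ipso-bromodecarboxylation: electrophilic bromine attacks the carboxyl-bearing C3 and the resulting 3H-indolium carboxylate expels CO2 to rearomatise as 7; the second equivalent brominates C2 of the 3-bromoindole by C3 attack followed by 1,2-bromine shift and proton loss. C4 and C7 lie on a doubly brominated, deactivated ring, and dry conditions keep the brominated indolenine from being trapped as an oxindole.

## Compound list

1 | 2-amino-4-bromobenzaldehyde | Nc1cc(Br)ccc1C=O | starting material
2 | 2-amino-4,5-dibromobenzaldehyde | Nc1cc(Br)c(Br)cc1C=O | intermediate
3 | ethyl diazoacetate | CCOC(=O)C=[N+]=[N-] | starting material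
4 | ethyl 2-(2-amino-4,5-dibromophenyl)-3-oxopropanoate (racemic, enolisable, not isolated) | CCOC(=O)C(C=O)c1cc(Br)c(Br)cc1N | intermediate
5 | ethyl 5,6-dibromo-1H-indole-3-carboxylate | CCOC(=O)c1c[nH]c2cc(Br)c(Br)cc12 | intermediate
6 | 5,6-dibromo-1H-indole-3-carboxylic acid | OC(=O)c1c[nH]c2cc(Br)c(Br)cc12 | intermediate
7 | 3,5,6-tribromo-1H-indole (not isolated) | Brc1c[nH]c2cc(Br)c(Br)cc12 | intermediate
8 | 2,3,5,6-tetrabromo-1H-indole | Brc1cc2[nH]c(Br)c(Br)c2cc1Br | target

## Step count and least certain steps

Total: 4 steps. Longest linear sequence: 4 steps (1 → 2 → 5 → 6 → 8); 3 enters in step 2.

**Step 2 (key step).** The most likely failure is a 1,2-hydride shift taking over from the aryl shift, because the two bromines lower the migratory aptitude of the ring. Partial binding of boron to the amino group would weaken the assistance by nitrogen further, and the hydride-shift pathway would drain material by lactamisation.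
Fallback: it sets out from 2 and gives up the diazo insertion.
- Wittig methoxymethylenation of 2 (Ph3P(CH2OMe)Cl, KOtBu, excess, THF, 0 °C to rt) should give 4,5-dibromo-2-(2-methoxyethenyl)aniline F1 as an E/Z mixture.
- Warm aqueous HCl in THF would hydrolyse the enol ether; the amine condenses with the unveiled arylacetaldehyde and methanol is lost, giving 5,6-dibromo-1H-indole F2.
- One equivalent of NBS in DMF at 0 °C brominates C3 and the route is rejoined at 7, which the second equivalent of NBS of step 4 carries on to 8.

The bromine pattern remains secured by 2.

**Step 4.** The most likely failure is over-oxidation in the second stage: the C3-brominated indolenine is intercepted by traces of water, or the free-NH product decays. The cause is that C2 is the less nucleophilic position and is slowed further by three bromines, so the sensitive intermediate lingers.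
Fallback: it sets out from 7, now isolated after a single equivalent of NBS, and comes back at 8.
- N1 is protected (Boc2O, cat. DMAP, MeCN) to give tert-butyl 3,5,6-tribromo-1H-indole-1-carboxylate F3.
- C2–H, the most acidic C–H between the carbamate nitrogen and C3–Br, is removed with LiN(iPr)2 in THF at −78 °C (an amide base, so no bromine–lithium exchange), and the anion is quenched with BrCl2C–CCl2Br to give tert-butyl 2,3,5,6-tetrabromo-1H-indole-1-carboxylate F4.
- TFA in CH2Cl2 at 0 °C removes the carbamate and gives 8.

The C2–Br bond is thus made by directed deprotonation and electrophilic quench instead of electrophilic substitution.

**Step 1.** The most likely failure is a second bromination at C3, because the amino group activates both its ortho and para positions and the monobromide is only moderately less reactive than 1; separation from over-brominated amino aldehyde would be tedious.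
Fallback: it sets out from 1 and moves the second bromination behind the ring closure.
- 1 is taken with 3 through the BF3·OEt2 reaction of step 2 to give ethyl 6-bromo-1H-indole-3-carboxylate F5.
- Br2 in AcOH at rt is then expected to enter C5, the benzo position para to N1, since electrophilic bromination of indole-3-carboxylic esters is known to converge on the 5,6-dibromide while the ester shields ring B.

The route is rejoined at 5, and 2 is bypassed.

## Further compounds

F1 | step 2 | 4,5-dibromo-2-(2-methoxyethenyl)aniline (E/Z mixture) | COC=Cc1cc(Br)c(Br)cc1N
F2 | step 2 | 5,6-dibromo-1H-indole | Brc1cc2cc[nH]c2cc1Br
F3 | step 4 | tert-butyl 3,5,6-tribromo-1H-indole-1-carboxylate | CC(C)(C)OC(=O)n1cc(Br)c2cc(Br)c(Br)cc21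
F4 | step 4 | tert-butyl 2,3,5,6-tetrabromo-1H-indole-1-carboxylate | CC(C)(C)OC(=O)n1c(Br)c(Br)c2cc(Br)c(Br)cc21
F5 | step 1 | ethyl 6-bromo-1H-indole-3-carboxylate | CCOC(=O)c1c[nH]c2cc(Br)ccc12
A1 | alternative 1 | N-(but-3-yn-1-yl)-N-ethynyl-4-methylbenzenesulfonamide | C#CCCN(C#C)S(=O)(=O)c1ccc(C)cc1
A2 | alternative 1 | bis(trimethylsilyl)acetylene | C[Si](C)(C)C#C[Si](C)(C)C
A3 | alternative 1 | 1-tosyl-5,6-bis(trimethylsilyl)indoline | Cc1ccc(cc1)S(=O)(=O)N1CCc2cc([Si](C)(C)C)c([Si](C)(C)C)cc21
A4 | alternative 2 | 3,4-dibromothiophene 1,1-dioxide | O=S1(=O)C=C(Br)C(Br)=C1
A5 | alternative 2 | tert-butyl 2,3-dihydro-1H-pyrrole-1-carboxylate | CC(C)(C)OC(=O)N1CCC=C1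
A6 | alternative 2 | racemic tert-butyl cis-5,6-dibromo-2,3,3a,7a-tetrahydro-1H-indole-1-carboxylate | CC(C)(C)OC(=O)N1CC[C@H]2C=C(Br)C(Br)=C[C@@H]12
A7 | alternative 3 | 4,5-dibromo-2-(trimethylsilyl)phenyl trifluoromethanesulfonate | C[Si](C)(C)c1cc(Br)c(Br)cc1OS(=O)(=O)C(F)(F)F
A8 | alternative 3 | methyl 2-[(tert-butoxycarbonyl)amino]prop-2-enoate | COC(=O)C(=C)NC(=O)OC(C)(C)C
A9 | alternative 3 | racemic methyl 1-(tert-butoxycarbonyl)-5,6-dibromoindoline-2-carboxylate | COC(=O)C1Cc2cc(Br)c(Br)cc2N1C(=O)OC(C)(C)C
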